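**A flat curve.** A product curve that flattens looks like a finished reaction. Yet the green run, which is the very flask asked about, stands at 600 min with 64% product, 0% substrate and 36.0% of the charge in neither reading.

| setting | green | flask |
|---|---|---|
| substrate | 0.20 M | 0.20 M |
| free catalyst | 0.26 mM | 0.26 mM |
| remark | the very flask that is asked about, followed so far |  |
| time |  | 10 h |

green run (percent of the substrate charged)

| time / min | product / % | substrate / % |
|---|---|---|
| 30.0 | 11 | 11 |
| 90.0 | 35 | 2 |
| 180 | 48 | 0 |
| 240 | 54 | 0 |
| 360 | 58 | 4 |
| 480 | 57 | 3 |
| 600 | 64 | 0 |

(standard deviation of a reading: 2 percentage points)

- product taken out counts as made
- the numbers in the tables scatter by 2 percentage points (one standard deviation)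
- additions bring no volume worth counting

- delta: at 10 h add free catalyst, 50.0% of the amount charged, then wait 3.0 h
- epsilon: at 10 h take out 90% of the product then present, then wait 3.0 h
- beta: at 10 h add substrate, 50.0% of the amount charged, then wait 3.0 h
- theta: change nothing and wait 3.0 h more

- product, in percent of the substrate first charged, at 10 h
- the remedy with the largest gain of product, or "none" below 2 percentage points (delta / epsilon / beta / theta / none)
- product present, with what was taken out counted in, in percent of the substrate first charged, after epsilon
- product present, with what was taken out counted in, in percent of the substrate first charged, after beta

**Two stretches.** The green run and the asked flask share one charge, so the useful comparison lies inside that run. Product gained 24 percentage points in 60.0 min, but 10 points in 360 min. The unread remainder meanwhile went from 63.0% at 90.0 min to 46.0% at 240 min. The rate thus fell far more than the remainder did, and this reckoning therefore takes the catalyst to be fading while material still waits.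

**Counting dose.** The three late readings average 59.7%, which is the estimate for 10 h. Delta brings 0.390 mM·h of charged dose, meaning catalyst put in times the time since, with any fading left out on both sides of the comparison. The green run reached that charged dose at 90.0 min, with a reading of 35% product. Assuming that equal charged dose converts an equal share, delta should gain 14 points. Beta, epsilon and theta add no fresh catalyst, so they rest on whatever free catalyst still works in the flask, and this reckoning chooses delta.

**The forecast.** The forecast gave 60% now, 61% after epsilon and 83% after beta, named beta as best, and cautioned: “One run cannot separate these”.

**The result.** The flask holds 63.1% and the best remedy is delta, with 64.8% after epsilon and 66.0% after beta. The gains are 12 points for delta, 1.7 points for epsilon, 2.9 points for beta and 1.3 points for theta.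

    free catalyst + product → spent catalyst B (k = 0.0305 M⁻¹ min⁻¹)
    2 free catalyst → spent catalyst A (k = 19.9 M⁻¹ min⁻¹)
    substrate → intermediate (k = 0.0773 min⁻¹)
    free catalyst + intermediate → free catalyst + product (k = 29.3 M⁻¹ min⁻¹)

**Fading clock.** In the flask, the half-life of intermediate by the catalysed step went from 99 min at 8.97 min to 40 h at 600 min, far longer than the 3.0 h of waiting. At that time 36.9% of the charge stands as intermediate and 3.78% of the catalyst is still free. The charged dose of 0.390 mM·h was reckoned at 14 points, and the flask gives 12 points.

**Second flask.** The neighbour flask charged with 6.5 × 10⁻⁵ M of free catalyst reaches by 10 h the charged dose the green run had at 150 min, where the green readings interpolate to 43.7%. The computed product of that neighbour flask is 40.9%, with 59.0% as intermediate.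

The data are simulated for an exercise, noise included.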